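**Plan**

1. Cuts: the four O–H are masked as O–Me. The bond from the bridging CH2 to the methyl-bearing ring A is cut to an aryllithium plus an aldehyde, both made from one monomer, (S)-herbertenediol dimethyl ether 9. In 9 the bond between the aryl-bearing quaternary ring carbon C1′ and its ring CH2 neighbour C5′ is cut, then the aryl–C1′ bond.
2. Enabling feature: C1′ carries the aryl group, a methyl group and the CMe2 carbon C2′. The methyl is read as a reduced formyl group, so each cyclopentane is the ring-contracted form of a 1-aryl-6,6-dimethylcyclohexene oxide whose epoxide CH becomes that exocyclic carbon, with the dimethoxyaryl group stabilising charge at C1′.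
3. Forward: aryl–C bond to 2,2-dimethylcyclohexanone (the six-membered ring is bought), alkene, epoxide, contraction to the cyclopentane, CHO to CH3. Then 9 is divided: one part is oxidised at the aryl methyl to aldehyde 10, the other is lithiated at the ring C–H next to OMe and added to 10. Deoxygenation and demethylation finish.
4. Stereochemistry: both (S) centres come from one catalytic Shi epoxidation; the epoxide configuration is passed to C1′ with inversion in the ring contraction, and a quaternary centre cannot epimerise afterwards.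

Key step: step 4

Remark: the D-fructose-derived Shi ketone is taken to attack alkene 5 on the same face as it does 1-phenylcyclohexene (which gives the (R,R)-oxide); if the hindered alkene reacts on the other face, the enantiomeric ketone from L-sorbose is used instead.

**Route**

Step 1
Reactants: 1 3,4-dimethoxytoluene; 2 2,2-dimethylcyclohexanone
Product: 4 racemic 1-(2,3-dimethoxy-5-methylphenyl)-2,2-dimethylcyclohexan-1-ol, via (2,3-dimethoxy-5-methylphenyl)lithium 3 (not isolated)
Conditions: n-BuLi, TMEDA, THF, 0 °C to rt; then 2, −78 °C to rt; then H2O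
Reagents that add atoms: none
Why: Directed ortho-metalation should place lithium on the ring C–H that is ortho to OMe and not flanked by the methyl group (the usual preference for 4-alkylveratroles), and the aryllithium then adds 1,2 to the ketone; the carbinol centre is racemic and is removed in step 2.

Step 2
Reactants: 4 racemic 1-(2,3-dimethoxy-5-methylphenyl)-2,2-dimethylcyclohexan-1-ol
Product: 5 1-(6,6-dimethylcyclohex-1-en-1-yl)-2,3-dimethoxy-5-methylbenzene
Conditions: POCl3, pyridine, 0 °C to 60 °C
Reagents that add atoms: none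
Why: Base-mediated dehydration of the tertiary benzylic alcohol through its dichlorophosphate (E2-type) can give only one alkene because the other neighbour of the carbinol carbon is the quaternary CMe2 carbon, and the basic medium avoids a Wagner–Meerwein methyl shift.

Step 3
Reactants: 5 1-(6,6-dimethylcyclohex-1-en-1-yl)-2,3-dimethoxy-5-methylbenzene
Product: 6 (1R,6R)-1-(2,3-dimethoxy-5-methylphenyl)-2,2-dimethyl-7-oxabicyclo[4.1.0]heptane
Conditions: D-fructose-derived Shi ketone (30 mol %), Oxone (2KHSO5·KHSO4·K2SO4), K2CO3, Bu4NHSO4, MeCN–CH2(OMe)2–aqueous buffer pH 10.5, 0 °C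
Reagents that add atoms: Oxone (potassium peroxymonosulfate, KHSO5), [K+].[O-]S(=O)(=O)OO
Why: Shi asymmetric epoxidation: the chiral dioxirane made in situ from the ketone transfers oxygen to one face of the trisubstituted aryl alkene through a spiro transition state, which should set both epoxide carbons as (1R,6R) by analogy with 1-arylcyclohexenes.

Step 4
Reactants: 6 (1R,6R)-1-(2,3-dimethoxy-5-methylphenyl)-2,2-dimethyl-7-oxabicyclo[4.1.0]heptane
Product: 7 (1R)-1-(2,3-dimethoxy-5-methylphenyl)-2,2-dimethylcyclopentane-1-carbaldehyde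
Conditions: Et2AlCl (1.0 equiv), PhMe, −78 °C; then 1 M HCl
Reagents that add atoms: none
Why: Et2AlCl binds the epoxide oxygen and the benzylic C–O bond ionises while the ring CH2 carbon attached to the epoxide CH, held roughly anti to the breaking bond in the fused bicycle, shifts to the benzylic carbon as the remaining C–O becomes the formyl C=O, so the six-membered ring is cut down to the cyclopentane and the quaternary carbon–CH2 bond is made in the same event. The closest known reaction type is the Lewis-acid Meinwald (semipinacol) rearrangement of 1-arylcycloalkene oxides to 1-arylcycloalkanecarbaldehydes, together with its enantiospecific variant in which aryl epoxides rearrange under Et2AlCl with inversion at the benzylic carbon. The cyclopentane is closed by a suprafacial 1,2-alkyl shift (ring contraction), not by an exo or endo attack of a chain. The quaternary stereocentre is controlled by the epoxide configuration, because the migrating carbon enters the benzylic carbon on the face opposite the departing oxygen, so the (1R,6R)-epoxide should give the (R)-aldehyde. The step needs ring-bond migration in preference to a 1,2-hydride shift (which would lead to 2-aryl-3,3-dimethylcyclohexanone) and migration faster than conformational relaxation of the cation; in the ion pair first formed the epoxide C–H bond lies near the nodal plane of the empty orbital, the bulky O–Al group and the crowded aryl/CMe2 flank disfavour the conformer needed for hydride shift, and toluene at −78 °C keeps the ion pair tight.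

Step 5
Reactants: 7 (1R)-1-(2,3-dimethoxy-5-methylphenyl)-2,2-dimethylcyclopentane-1-carbaldehyde
Product: 9 1,2-dimethoxy-5-methyl-3-[(1S)-1,2,2-trimethylcyclopentyl]benzene, via aldehyde hydrazone 8 (not isolated)
Conditions: N2H4·H2O, KOH, diethylene glycol, 130 °C then 200 °C
Reagents that add atoms: none
Why: Wolff–Kishner reduction (Huang-Minlon procedure) turns the non-enolisable neopentyl aldehyde into the methyl group; the quaternary centre has no α-hydrogen and cannot epimerise, and its descriptor changes from R to S only because CHO becomes CH3.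

Step 6
Reactants: 9 1,2-dimethoxy-5-methyl-3-[(1S)-1,2,2-trimethylcyclopentyl]benzene
Product: 10 3,4-dimethoxy-5-[(1S)-1,2,2-trimethylcyclopentyl]benzaldehyde
Conditions: IBX (3 equiv), DMSO–PhF 1:2, 85 °C
Reagents that add atoms: IBX (2-iodoxybenzoic acid), O=C1OI(=O)(O)c2ccccc12
Why: Single-electron-transfer benzylic oxidation with IBX (Nicolaou benzylic oxidation) should act on the electron-rich arene, whose only benzylic C–H bonds are those of the aryl methyl group, and is expected to stop at the aldehyde.

Step 7
Reactants: 9 1,2-dimethoxy-5-methyl-3-[(1S)-1,2,2-trimethylcyclopentyl]benzene; 10 3,4-dimethoxy-5-[(1S)-1,2,2-trimethylcyclopentyl]benzaldehyde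
Product: 12 [2,3-dimethoxy-6-methyl-4-[(1S)-1,2,2-trimethylcyclopentyl]phenyl][3,4-dimethoxy-5-[(1S)-1,2,2-trimethylcyclopentyl]phenyl]methanol (both carbinol epimers), via 2,3-dimethoxy-6-methyl-4-[(1S)-1,2,2-trimethylcyclopentyl]phenyllithium 11 (not isolated)
Conditions: 9, n-BuLi, TMEDA, Et2O, 0 °C to rt; then 10, −78 °C to rt; then H2O
Reagents that add atoms: none
Why: Directed ortho-metalation of 9 can occur only at the single ring C–H ortho to an OMe group (between OMe and CH3), and 1,2-addition of this aryllithium to the aldehyde fixes the bridge carbon at the correct ring position; the carbinol centre is formed without control and is removed in step 8.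

Step 8
Reactants: 12 [2,3-dimethoxy-6-methyl-4-[(1S)-1,2,2-trimethylcyclopentyl]phenyl][3,4-dimethoxy-5-[(1S)-1,2,2-trimethylcyclopentyl]phenyl]methanol
Product: 13 1-[[3,4-dimethoxy-5-[(1S)-1,2,2-trimethylcyclopentyl]phenyl]methyl]-2,3-dimethoxy-6-methyl-4-[(1S)-1,2,2-trimethylcyclopentyl]benzene
Conditions: Et3SiH, CF3CO2H, CH2Cl2, 0 °C
Reagents that add atoms: none
Why: Ionic hydrogenation: the doubly benzylic, electron-rich carbinol should ionise readily in acid and the diarylmethyl cation is reduced by hydride transfer from the silane.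

Step 9
Reactants: 13 1-[[3,4-dimethoxy-5-[(1S)-1,2,2-trimethylcyclopentyl]phenyl]methyl]-2,3-dimethoxy-6-methyl-4-[(1S)-1,2,2-trimethylcyclopentyl]benzene
Product: 14 3-[[3,4-dihydroxy-5-[(1S)-1,2,2-trimethylcyclopentyl]phenyl]methyl]-4-methyl-6-[(1S)-1,2,2-trimethylcyclopentyl]benzene-1,2-diol (target)
Conditions: BBr3 (excess), CH2Cl2, −78 °C to rt; then H2O; work-up under argon
Reagents that add atoms: none
Why: Lewis-acid cleavage of the four aryl methyl ethers with BBr3 (bromide attack on the O-methyl of the boron-bound ether) should free both catechols without touching the diarylmethane or the quaternary centres.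

**Compound list**

1 | 3,4-dimethoxytoluene (1,2-dimethoxy-4-methylbenzene) | COc1ccc(C)cc1OC | starting material
2 | 2,2-dimethylcyclohexanone | CC1(C)CCCCC1=O | starting material
3 | (2,3-dimethoxy-5-methylphenyl)lithium | [Li]c1cc(C)cc(OC)c1OC | intermediate
4 | racemic 1-(2,3-dimethoxy-5-methylphenyl)-2,2-dimethylcyclohexan-1-ol | COc1cc(C)cc(C2(O)CCCCC2(C)C)c1OC | intermediate
5 | 1-(6,6-dimethylcyclohex-1-en-1-yl)-2,3-dimethoxy-5-methylbenzene | COc1cc(C)cc(C2=CCCCC2(C)C)c1OC | intermediate
6 | (1R,6R)-1-(2,3-dimethoxy-5-methylphenyl)-2,2-dimethyl-7-oxabicyclo[4.1.0]heptane | COc1cc(C)cc([C@@]23O[C@@H]2CCCC3(C)C)c1OC | intermediate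
7 | (1R)-1-(2,3-dimethoxy-5-methylphenyl)-2,2-dimethylcyclopentane-1-carbaldehyde | COc1cc(C)cc([C@@]2(C=O)CCCC2(C)C)c1OC | intermediate
8 | hydrazone of aldehyde 7 | COc1cc(C)cc([C@@]2(C=NN)CCCC2(C)C)c1OC | intermediate
9 | 1,2-dimethoxy-5-methyl-3-[(1S)-1,2,2-trimethylcyclopentyl]benzene ((S)-herbertenediol dimethyl ether) | COc1cc(C)cc([C@@]2(C)CCCC2(C)C)c1OC | intermediate
10 | 3,4-dimethoxy-5-[(1S)-1,2,2-trimethylcyclopentyl]benzaldehyde | COc1cc(C=O)cc([C@@]2(C)CCCC2(C)C)c1OC | intermediate
11 | 2,3-dimethoxy-6-methyl-4-[(1S)-1,2,2-trimethylcyclopentyl]phenyllithium | [Li]c1c(C)cc([C@@]2(C)CCCC2(C)C)c(OC)c1OC | intermediate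
12 | [2,3-dimethoxy-6-methyl-4-[(1S)-1,2,2-trimethylcyclopentyl]phenyl][3,4-dimethoxy-5-[(1S)-1,2,2-trimethylcyclopentyl]phenyl]methanol, both carbinol epimers | Cc1cc([C@@]2(C)CCCC2(C)C)c(OC)c(OC)c1C(O)c1cc(OC)c(OC)c([C@@]2(C)CCCC2(C)C)c1 | intermediate
13 | 1-[[3,4-dimethoxy-5-[(1S)-1,2,2-trimethylcyclopentyl]phenyl]methyl]-2,3-dimethoxy-6-methyl-4-[(1S)-1,2,2-trimethylcyclopentyl]benzene | Cc1cc([C@@]2(C)CCCC2(C)C)c(OC)c(OC)c1Cc1cc(OC)c(OC)c([C@@]2(C)CCCC2(C)C)c1 | intermediate
14 | 3-[[3,4-dihydroxy-5-[(1S)-1,2,2-trimethylcyclopentyl]phenyl]methyl]-4-methyl-6-[(1S)-1,2,2-trimethylcyclopentyl]benzene-1,2-diol | Cc1cc([C@@]2(C)CCCC2(C)C)c(O)c(O)c1Cc1cc(O)c(O)c([C@@]2(C)CCCC2(C)C)c1 | target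

**Count and risks**

Total step count: 9. Longest linear sequence: 9 steps (1 to 14; compound 9 supplies both halves).

Most likely to fail, in this order:

Step 4. The stereochemical information may be lost if the benzylic cation lives long enough to relax conformationally before the ring bond migrates, or the reaction may be diverted into a 1,2-hydride shift. Fallback, setting out from 5 and returning at 7: alkene 5 is epoxidised with the enantiomeric Shi ketone (made from L-sorbose) to give (1S,6S)-1-(2,3-dimethoxy-5-methylphenyl)-2,2-dimethyl-7-oxabicyclo[4.1.0]heptane F1. F1 is opened with MgBr2·OEt2 in Et2O–PhMe; bromide should enter the benzylic carbon anti to oxygen and give the bromomagnesium alkoxide of (1S,2R)-2-bromo-2-(2,3-dimethoxy-5-methylphenyl)-3,3-dimethylcyclohexan-1-ol F2, which is not isolated. On warming, the ring bond that lies antiperiplanar to the equatorial C–Br bond should migrate with loss of bromide (halohydrin semipinacol ring contraction). Two inversions at the benzylic carbon amount to net retention, so the (1S,6S)-epoxide leads to the same (R)-aldehyde 7, and a leaving group with a defined anti ring bond replaces the free cation.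

Step 3. Facial selectivity or conversion may be poor because the CMe2 group and the ortho-methoxy group crowd the transition state of oxygen transfer. Fallback, setting out from 5 and returning at 7: 5 is epoxidised with mCPBA (NaHCO3, CH2Cl2) to the racemic epoxide F3. The step 4 conditions then give racemic 1-(2,3-dimethoxy-5-methylphenyl)-2,2-dimethylcyclopentane-1-carbaldehyde F4. F4 is condensed with (1R,2R)-N,N′-dimethyl-1,2-diphenylethane-1,2-diamine (4 Å molecular sieves, PhMe) to two diastereomeric aminals, which are separated by chromatography or crystallisation. The aminal of the (R)-aldehyde, (4R,5R)-2-[(1R)-1-(2,3-dimethoxy-5-methylphenyl)-2,2-dimethylcyclopentyl]-1,3-dimethyl-4,5-diphenylimidazolidine F5, is hydrolysed with dilute aqueous HCl to 7.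

Step 6. Oxidation may run past the aldehyde or attack the electron-rich ring instead of converting the methyl group cleanly. Fallback, setting out from 9 and returning at 13 (steps 7 and 8 are then not needed): radical-chain bromination of 9 (NBS, AIBN, PhCF3, reflux, light) gives 5-(bromomethyl)-1,2-dimethoxy-3-[(1S)-1,2,2-trimethylcyclopentyl]benzene F6. A second portion of 9 is lithiated as in step 7 and transmetalated with ZnCl2 to chloro[2,3-dimethoxy-6-methyl-4-[(1S)-1,2,2-trimethylcyclopentyl]phenyl]zinc F7. Negishi coupling of F6 with F7 (Pd(PPh3)4, a zerovalent palladium catalyst, THF, 50 °C) gives 13 directly.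

**Further compounds**

F1 | step 4 | (1S,6S)-1-(2,3-dimethoxy-5-methylphenyl)-2,2-dimethyl-7-oxabicyclo[4.1.0]heptane | COc1cc(C)cc([C@]23O[C@H]2CCCC3(C)C)c1OC
F2 | step 4 | (1S,2R)-2-bromo-2-(2,3-dimethoxy-5-methylphenyl)-3,3-dimethylcyclohexan-1-ol (formed as its bromomagnesium alkoxide) | COc1cc(C)cc([C@@]2(Br)[C@@H](O)CCCC2(C)C)c1OC
F3 | step 3 | racemic 1-(2,3-dimethoxy-5-methylphenyl)-2,2-dimethyl-7-oxabicyclo[4.1.0]heptane | COc1cc(C)cc(C23OC2CCCC3(C)C)c1OC
F4 | step 3 | racemic 1-(2,3-dimethoxy-5-methylphenyl)-2,2-dimethylcyclopentane-1-carbaldehyde | COc1cc(C)cc(C2(C=O)CCCC2(C)C)c1OC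
F5 | step 3 | (4R,5R)-2-[(1R)-1-(2,3-dimethoxy-5-methylphenyl)-2,2-dimethylcyclopentyl]-1,3-dimethyl-4,5-diphenylimidazolidine | COc1cc(C)cc([C@@]2(C3N(C)[C@H](c4ccccc4)[C@@H](c4ccccc4)N3C)CCCC2(C)C)c1OC
F6 | step 6 | 5-(bromomethyl)-1,2-dimethoxy-3-[(1S)-1,2,2-trimethylcyclopentyl]benzene | COc1cc(CBr)cc([C@@]2(C)CCCC2(C)C)c1OC
F7 | step 6 | chloro[2,3-dimethoxy-6-methyl-4-[(1S)-1,2,2-trimethylcyclopentyl]phenyl]zinc | Cl[Zn]c1c(C)cc([C@@]2(C)CCCC2(C)C)c(OC)c1OC
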